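**Retrosynthetic overview**

1. Target 26 is a heptaphenol, freed last from its heptabenzyl ether 25. Its rings are A (dioxygenated benzene), B (indane five-membered ring), C (cyclopentane), D (cyclohex-4-ene-1,3-dione) and E (cyclopentanone). Rings D and E form a bicyclo[3.2.1]oct-3-ene-2,8-dione that shares the quaternary carbon, the bridging C=O and the bridgehead CH.
2. Key disconnection: ring D is cut at its two acyl bonds, enone C=O to bridgehead CH and bridging C=O to quaternary carbon. This leads back to enoyl thioester 23 with a pendant methyl ester, and one base-mediated double Claisen closes ring E and then ring D.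
3. Enabling feature: in ring D both carbonyl carbons are acyl carbons placed 1,3 across the bridgehead CH. The quaternary carbon shared by rings C, D and E is the γ-carbon of the enone, and the bridgehead CH is α to the bridging ketone, so ring D is the retron of a γ-acylation followed by an α-acylation.
4. Side chain of 23: the first benzylic carbon comes from iridium-catalysed allylic alkylation of ketone 10, the chain is extended by cross-metathesis, and the second benzylic carbon comes from rhodium-catalysed aryl conjugate addition. The enoyl thioester comes from a thioester aldol addition and dehydration.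
5. Ring order: C (two copper-catalysed aryl additions starting from enone 1), then B (aldol, then Friedel–Crafts closure onto ring A), then E and D together.

Key step: step 13

Assumption (chemistry): the ligand antipodes in steps 8 and 10 are those that give the configurations drawn (catalyst control), and the epimerisable C2 centre of 16–23 is drawn as the epimer trans to the C3 aryl group. Locants C1, C2, C3, C3a, C8, C8a refer to the cyclopenta[a]indenone core of 10.

**Step 1**
Reactants: 1 (4R)-4-[(tert-butyldimethylsilyl)oxy]cyclopent-2-en-1-one; 2 [4-(benzyloxy)phenyl]magnesium bromide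
Product: 4 (4R)-4-[4-(benzyloxy)phenyl]cyclopent-2-en-1-one, via trans-3-aryl-4-silyloxycyclopentanone 3 (not isolated)
Conditions: CuBr·SMe2 (10 mol%), THF, −78 °C; aq. NH4Cl; then DBU, CH2Cl2, 0 °C
Reagents that add atoms: none
Why: Copper-catalysed conjugate addition of the aryl Grignard reagent should occur anti to the C4 silyloxy group, and E1cB loss of silanolate then gives the 4-aryl enone, so the aryl-bearing stereocenter is set by the commercial (4R)-silyl ether.

**Step 2**
Reactants: 4 (4R)-4-[4-(benzyloxy)phenyl]cyclopent-2-en-1-one; 5 1,3-bis(benzyloxy)-5-bromobenzene; 6 4-(benzyloxy)benzaldehyde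
Product: 8 (2S,3S,4R)-4-[4-(benzyloxy)phenyl]-3-[3,5-bis(benzyloxy)phenyl]-2-{[4-(benzyloxy)phenyl](hydroxy)methyl}cyclopentan-1-one, via aryl Grignard reagent 7 (not isolated)
Conditions: 5, Mg, THF, 23 °C; then CuBr·SMe2 (10 mol%), 4, −78 °C; then 6, −78 °C; aq. NH4Cl
Reagents that add atoms: none
Why: Copper-catalysed conjugate addition anti to the C4 aryl group should give a regiodefined magnesium enolate at C2, which is trapped by the aldehyde anti to the new C3 aryl group (three-component conjugate addition–aldol coupling); the carbinol centre is lost in step 3.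

**Step 3**
Reactants: 8 (2S,3S,4R)-4-[4-(benzyloxy)phenyl]-3-[3,5-bis(benzyloxy)phenyl]-2-{[4-(benzyloxy)phenyl](hydroxy)methyl}cyclopentan-1-one
Product: 10 (3R,3aS,8R,8aR)-5,7-bis(benzyloxy)-3,8-bis[4-(benzyloxy)phenyl]-3,3a,8,8a-tetrahydro-2H-cyclopenta[a]inden-1-one, via (E)-benzylidene ketone 9 (not isolated)
Conditions: BF3·OEt2 (20 mol%), CH2Cl2, −20 → 23 °C
Reagents that add atoms: none
Why: The Lewis acid should effect E1 dehydration to the (E)-enone and then an intramolecular Friedel–Crafts (Michael-type) alkylation by an ortho carbon of the dibenzyloxyphenyl ring, which can reach the benzylic carbon from one face only, so ring B closes with the C8 aryl group on the convex face and ketonisation gives the cis ring fusion at C8a.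

**Step 4**
Reactants: 10 (3R,3aS,8R,8aR)-5,7-bis(benzyloxy)-3,8-bis[4-(benzyloxy)phenyl]-3,3a,8,8a-tetrahydro-2H-cyclopenta[a]inden-1-one
Product: 11 trimethylsilyl enol ether of 10 (C1–OSiMe3, C1=C2)
Conditions: LiN(i-Pr)2, Me3SiCl, THF, −78 °C
Reagents that add atoms: chlorotrimethylsilane, C[Si](C)(C)Cl
Why: Kinetic deprotonation should take the unhindered C2 methylene in preference to the ring-fusion methine, and O-silylation fixes this regiochemistry (kinetic silyl enol ether formation).

**Step 5**
Reactants: 6 4-(benzyloxy)benzaldehyde; 12 ethyl (triphenylphosphoranylidene)acetate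
Product: 13 ethyl (2E)-3-[4-(benzyloxy)phenyl]prop-2-enoate
Conditions: toluene, 80 °C
Reagents that add atoms: none
Why: Wittig olefination with a stabilised ylide should give the (E)-cinnamate.

**Step 6**
Reactants: 13 ethyl (2E)-3-[4-(benzyloxy)phenyl]prop-2-enoate
Product: 14 (2E)-3-[4-(benzyloxy)phenyl]prop-2-en-1-ol
Conditions: i-Bu2AlH (2.2 equiv), CH2Cl2, −78 °C; aq. Rochelle salt
Reagents that add atoms: none
Why: 1,2-Reduction of the conjugated ester with i-Bu2AlH should give the allylic alcohol without touching the alkene.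

**Step 7**
Reactants: 14 (2E)-3-[4-(benzyloxy)phenyl]prop-2-en-1-ol
Product: 15 (2E)-3-[4-(benzyloxy)phenyl]prop-2-en-1-yl methyl carbonate
Conditions: ClCO2Me, pyridine, CH2Cl2, 0 °C
Reagents that add atoms: methyl chloroformate, COC(=O)Cl
Why: Acylation of the primary alcohol gives the linear allylic carbonate needed for allyl-iridium formation (carbonate formation).

**Step 8**
Reactants: 11 trimethylsilyl enol ether of 10; 15 (2E)-3-[4-(benzyloxy)phenyl]prop-2-en-1-yl methyl carbonate
Product: 16 ketone 10 bearing at C2 (2R, trans to the C3 aryl group) a (1R)-1-[4-(benzyloxy)phenyl]prop-2-en-1-yl group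
Conditions: [Ir(cod)Cl]2 (2 mol%), binaphthol-derived N,N-bis(1-phenylethyl)phosphoramidite (4 mol%, antipode as assumed), CsF, ZnF2, DME, 50 °C
Reagents that add atoms: none
Why: Iridium-catalysed asymmetric allylic alkylation of the fluoride-activated enol silane should be branched-selective, the phosphoramidite antipode fixing the new benzylic stereocenter, while C2 is epimerisable and is planarised again in step 13.

**Step 9**
Reactants: 16 C2-allylated ketone; 17 methyl acrylate
Product: 18 methyl (2E,4R)-4-[4-(benzyloxy)phenyl]-4-[C2 of ketone 10 (2R)]but-2-enoate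
Conditions: 17 (5 equiv), second-generation Hoveyda–Grubbs catalyst (5 mol%), CH2Cl2, 40 °C
Reagents that add atoms: none
Why: Olefin cross-metathesis of the terminal alkene with an excess of the electron-poor acrylate should give the (E)-enoate selectively.

**Step 10**
Reactants: 18 methyl (2E,4R)-enoate; 19 [3,5-bis(benzyloxy)phenyl]boronic acid
Product: 20 methyl (3S,4R)-3-[3,5-bis(benzyloxy)phenyl]-4-[4-(benzyloxy)phenyl]-4-[C2 of ketone 10 (2R)]butanoate
Conditions: 19 (2 equiv), [RhCl(C2H4)2]2 (2.5 mol%), chiral 2,5-diphenylbicyclo[2.2.2]octa-2,5-diene (5.5 mol%, antipode as assumed), KOH (20 mol%), dioxane/H2O, 40 °C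
Reagents that add atoms: none
Why: The Hayashi–Miyaura rhodium-catalysed conjugate addition delivers the aryl group to the β-carbon of the enoate, the chiral diene controlling the face so that the two benzylic aryl groups end up in the relative arrangement required for ring E.

**Step 11**
Reactants: 20 methyl (3S,4R)-diarylbutanoate ketone; 21 S-ethyl ethanethioate
Product: 22 tertiary aldol adduct of 20 (C1(OH)–CH2C(=O)SEt, C1 configuration not assigned)
Conditions: 21, LiN(i-Pr)2, THF, −78 °C; CeCl3; then 20, −78 °C; aq. NH4Cl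
Reagents that add atoms: none
Why: Aldol addition of the thioester enolate to the ketone should be chemoselective over the methyl ester at −78 °C, the cerium enolate suppressing enolisation of the hindered ketone; the carbinol centre is removed in step 12.

**Step 12**
Reactants: 22 tertiary aldol adduct
Product: 23 S-ethyl (2E)-2-[C1-ylidene of the core of 10]ethanethioate carrying the side chain of 20 (exocyclic C1=CH–C(=O)SEt, thioester on the C2 side)
Conditions: MeSO2Cl, Et3N (excess), CH2Cl2, 0 → 23 °C
Reagents that add atoms: none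
Why: Mesylation followed by E1cB elimination through the thioester enolate should give the conjugated exocyclic enoyl thioester; either alkene geometry is usable in step 13, and the (E)-isomer is the one listed.

**Step 13**
Reactants: 23 S-ethyl (2E)-enoyl thioester
Product: 25 hepta-O-benzyl ether of 26, via monocyclised keto thioester 24 (not isolated)
Conditions: LiN(SiMe3)2 (1.2 equiv), THF, −78 → 0 °C (23 added to the base); aq. NH4Cl at −20 °C
Reagents that add atoms: none
Why: Proposed new method: LiN(SiMe3)2 removes a γ-hydrogen of the enoyl thioester, which is far more acidic than the α-hydrogens of the methyl ester, and the γ-carbon of the dienolate acylates the pendant ester in a 5-(enolexo)-exo-trig closure of ring E to give 24; the expelled methoxide enolises the new ketone at its only α-CH2, and this enolate acylates the thioester carbonyl in a 6-(enolendo)-exo-trig closure of ring D with loss of ethanethiolate. The closest known reactions are the Dieckmann condensation, the intramolecular γ-acylation of ester dienolates (vinylogous Claisen) and the C-acylation of ketone enolates by thioesters; their tandem use to reach a bridged, non-enolisable 1,3-dione is new. The quaternary centre is controlled by allylic 1,3-strain, which holds the side-chain C–H in the plane of the dienolate so that the tethered ester reaches only the face syn to the C3 aryl group, and the bridgehead CH follows from the ring constraint. The step needs γ- over α-acylation (five- against seven-membered ring), the enoyl geometry with the thioester syn to the quaternary carbon (the two geometries should interconvert through reversible γ-deprotonation at the ring-fusion carbon and only one can close), and no retro-Claisen opening (the only base left at the end is a thiolate, a poor nucleophile towards ketones).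

**Step 14**
Reactants: 25 hepta-O-benzyl ether of 26
Product: 26 target CNP0407321.1
Conditions: BCl3 (excess), C6HMe5, CH2Cl2, −78 °C; MeOH
Reagents that add atoms: none
Why: Lewis-acid cleavage of the aryl benzyl ethers with pentamethylbenzene as cation scavenger should free all seven phenols at low temperature without touching the enone, the diketone or the benzylic stereocenters (BCl3/pentamethylbenzene debenzylation).

**Compound list**

1 | (4R)-4-[(tert-butyldimethylsilyl)oxy]cyclopent-2-en-1-one | O=C1C[C@@H](O[Si](C)(C)C(C)(C)C)C=C1 | starting material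
2 | [4-(benzyloxy)phenyl]magnesium bromide | Br[Mg]c1ccc(OCc2ccccc2)cc1 | starting material
3 | (3S,4R)-3-[4-(benzyloxy)phenyl]-4-[(tert-butyldimethylsilyl)oxy]cyclopentan-1-one | O=C1C[C@@H](O[Si](C)(C)C(C)(C)C)[C@H](c3ccc(OCc5ccccc5)cc3)C1 | intermediate
4 | (4R)-4-[4-(benzyloxy)phenyl]cyclopent-2-en-1-one | O=C1C=C[C@H](c3ccc(OCc5ccccc5)cc3)C1 | intermediate
5 | 1,3-bis(benzyloxy)-5-bromobenzene | Brc1cc(OCc2ccccc2)cc(OCc2ccccc2)c1 | starting material
6 | 4-(benzyloxy)benzaldehyde | O=Cc1ccc(OCc2ccccc2)cc1 | starting material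
7 | [3,5-bis(benzyloxy)phenyl]magnesium bromide | Br[Mg]c1cc(OCc2ccccc2)cc(OCc2ccccc2)c1 | intermediate
8 | (2S,3S,4R)-4-[4-(benzyloxy)phenyl]-3-[3,5-bis(benzyloxy)phenyl]-2-{[4-(benzyloxy)phenyl](hydroxy)methyl}cyclopentan-1-one (all-trans ring, carbinol epimers) | O=C1[C@H](C(O)c4ccc(OCc5ccccc5)cc4)[C@@H](c4cc(OCc5ccccc5)cc(OCc5ccccc5)c4)[C@H](c3ccc(OCc5ccccc5)cc3)C1 | intermediate
9 | (2E,3R,4R)-4-[4-(benzyloxy)phenyl]-2-[4-(benzyloxy)benzylidene]-3-[3,5-bis(benzyloxy)phenyl]cyclopentan-1-one | O=C1/C(=C/c4ccc(OCc5ccccc5)cc4)[C@@H](c4cc(OCc5ccccc5)cc(OCc5ccccc5)c4)[C@H](c3ccc(OCc5ccccc5)cc3)C1 | intermediate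
10 | (3R,3aS,8R,8aR)-5,7-bis(benzyloxy)-3,8-bis[4-(benzyloxy)phenyl]-3,3a,8,8a-tetrahydro-2H-cyclopenta[a]inden-1-one (rings A, B, C; cis ring fusion, both aryl groups on the convex face) | O=C1[C@H]2[C@H](c3ccc(OCc5ccccc5)cc3)c3c(OCc5ccccc5)cc(OCc5ccccc5)cc3[C@H]2[C@H](c3ccc(OCc5ccccc5)cc3)C1 | intermediate
11 | trimethylsilyl enol ether of 10 (C1–OSiMe3, C1=C2; other centres as in 10) | C[Si](C)(C)OC=1[C@H]2[C@H](c3ccc(OCc5ccccc5)cc3)c3c(OCc5ccccc5)cc(OCc5ccccc5)cc3[C@H]2[C@H](c3ccc(OCc5ccccc5)cc3)C=1 | intermediate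
12 | ethyl (triphenylphosphoranylidene)acetate | CCOC(=O)C=P(c1ccccc1)(c1ccccc1)c1ccccc1 | starting material
13 | ethyl (2E)-3-[4-(benzyloxy)phenyl]prop-2-enoate | CCOC(=O)/C=C/c1ccc(OCc2ccccc2)cc1 | intermediate
14 | (2E)-3-[4-(benzyloxy)phenyl]prop-2-en-1-ol | OC/C=C/c1ccc(OCc2ccccc2)cc1 | intermediate
15 | (2E)-3-[4-(benzyloxy)phenyl]prop-2-en-1-yl methyl carbonate | COC(=O)OC/C=C/c1ccc(OCc2ccccc2)cc1 | intermediate
16 | ketone 10 bearing at C2 (2R, trans to the C3 aryl group) a (1R)-1-[4-(benzyloxy)phenyl]prop-2-en-1-yl group | O=C1[C@H]2[C@H](c3ccc(OCc5ccccc5)cc3)c3c(OCc5ccccc5)cc(OCc5ccccc5)cc3[C@H]2[C@H](c3ccc(OCc5ccccc5)cc3)[C@H]1[C@@H](C=C)c1ccc(OCc5ccccc5)cc1 | intermediate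
17 | methyl acrylate | C=CC(=O)OC | starting material
18 | methyl (2E,4R)-4-[4-(benzyloxy)phenyl]-4-[C2 of ketone 10 (2R)]but-2-enoate | O=C1[C@H]2[C@H](c3ccc(OCc5ccccc5)cc3)c3c(OCc5ccccc5)cc(OCc5ccccc5)cc3[C@H]2[C@H](c3ccc(OCc5ccccc5)cc3)[C@H]1[C@@H](/C=C/C(=O)OC)c1ccc(OCc5ccccc5)cc1 | intermediate
19 | [3,5-bis(benzyloxy)phenyl]boronic acid | OB(O)c1cc(OCc2ccccc2)cc(OCc2ccccc2)c1 | starting material
20 | methyl (3S,4R)-3-[3,5-bis(benzyloxy)phenyl]-4-[4-(benzyloxy)phenyl]-4-[C2 of ketone 10 (2R)]butanoate | O=C1[C@H]2[C@H](c3ccc(OCc5ccccc5)cc3)c3c(OCc5ccccc5)cc(OCc5ccccc5)cc3[C@H]2[C@H](c3ccc(OCc5ccccc5)cc3)[C@H]1[C@@H]([C@H](CC(=O)OC)c1cc(OCc5ccccc5)cc(OCc5ccccc5)c1)c1ccc(OCc5ccccc5)cc1 | intermediate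
21 | S-ethyl ethanethioate | CCSC(C)=O | starting material
22 | tertiary aldol adduct of 20: C1 carries OH and CH2C(=O)SEt (C1 configuration not assigned; other centres as in 20) | CCSC(=O)CC1(O)[C@H]2[C@H](c3ccc(OCc5ccccc5)cc3)c3c(OCc5ccccc5)cc(OCc5ccccc5)cc3[C@H]2[C@H](c3ccc(OCc5ccccc5)cc3)[C@H]1[C@@H]([C@H](CC(=O)OC)c1cc(OCc5ccccc5)cc(OCc5ccccc5)c1)c1ccc(OCc5ccccc5)cc1 | intermediate
23 | S-ethyl (2E)-enoyl thioester: exocyclic C1=CH–C(=O)SEt on the core of 20, thioester on the C2 side (the other alkene isomer may accompany it) | CCSC(=O)/C=C1/[C@H]2[C@H](c3ccc(OCc5ccccc5)cc3)c3c(OCc5ccccc5)cc(OCc5ccccc5)cc3[C@H]2[C@H](c3ccc(OCc5ccccc5)cc3)[C@H]1[C@@H]([C@H](CC(=O)OC)c1cc(OCc5ccccc5)cc(OCc5ccccc5)c1)c1ccc(OCc5ccccc5)cc1 | intermediate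
24 | monocyclised keto thioester: C2 of 23 acylated by the ester carbonyl (ring E closed as a spiro cyclopentanone, enoyl thioester intact) | CCSC(=O)/C=C1/[C@H]2[C@H](c3ccc(OCc5ccccc5)cc3)c3c(OCc5ccccc5)cc(OCc5ccccc5)cc3[C@H]2[C@H](c3ccc(OCc5ccccc5)cc3)[C@]12C(=O)C[C@H](c1cc(OCc5ccccc5)cc(OCc5ccccc5)c1)[C@H]2c1ccc(OCc5ccccc5)cc1 | intermediate
25 | hepta-O-benzyl ether of 26 (all seven phenols as benzyl ethers, stereocenters as in 26) | O=C1C=C2[C@H]3[C@H](c4ccc(OCc5ccccc5)cc4)c4c(OCc5ccccc5)cc(OCc5ccccc5)cc4[C@H]3[C@H](c3ccc(OCc5ccccc5)cc3)[C@]23C(=O)[C@H]1[C@H](c1cc(OCc5ccccc5)cc(OCc5ccccc5)c1)[C@H]3c1ccc(OCc5ccccc5)cc1 | intermediate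
26 | target CNP0407321.1 | O=C1C=C2[C@H]3[C@H](c4ccc(O)cc4)c4c(O)cc(O)cc4[C@H]3[C@H](c3ccc(O)cc3)[C@]23C(=O)[C@H]1[C@H](c1cc(O)cc(O)c1)[C@H]3c1ccc(O)cc1 | target

**Step count and risks**

Total step count: 14. Longest linear sequence: 11 steps (steps 1–4 and 8–14).

Steps most likely to fail:

Step 13 (proposed new method). The cascade may stall after the first ring because the enoyl geometry does not equilibrate. The hindered γ-carbon may be acylated too slowly relative to proton shuffling or seven-membered α-acylation. The strained diketone may reopen by retro-Claisen cleavage. The fallback sets out from 20 and uses known chemistry with a different closure of ring D. A Dieckmann condensation of the C2 ketone enolate onto the methyl ester (NaH, THF) should give the spiro 1,3-diketone F1, with the same allylic-strain control of the quaternary centre. Soft enolisation (MgBr2·OEt2, i-Pr2NEt) and C-acetylation with 1-acetylbenzotriazole at the ring-E methylene should give the triketone F2. An acid- or amine-catalysed intramolecular aldol condensation of the acetyl methyl group onto the ring-C ketone then closes ring D through its C=C bond and comes back to the route at 25.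

Step 8. The hindered chiral enolate may react slowly, give linear instead of branched product, or show mismatched double stereodifferentiation at the benzylic carbon. The fallback sets out from 10 (with 6 for the acceptor). A Henry condensation of 6 with nitromethane should give 1-(benzyloxy)-4-[(E)-2-nitroethenyl]benzene F3. An enamine-catalysed Michael addition of 10 (chiral pyrrolidine–thiourea catalyst, reaction at the C2 methylene) should give the nitro ketone F4 with the benzylic centre under catalyst control. A Nef reaction (NaOMe, then cold H2SO4) should give the aldehyde F5, and a Horner–Wadsworth–Emmons reaction with trimethyl phosphonoacetate (LiCl, i-Pr2NEt) comes back to the route at 18.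

Step 10. Aryl transfer to the γ-branched enoate may be slow, so that protodeboronation takes over, or the facial selectivity may be eroded by the adjacent stereocenter. The fallback sets out from 18 and sets the stereocenter by hydride instead of aryl delivery. An oxidative Heck arylation with 19 (Pd(OAc)2, O2) should give the β,β-disubstituted enoate methyl (2E,4R)-3-[3,5-bis(benzyloxy)phenyl]-4-[4-(benzyloxy)phenyl]-4-[C2 of ketone 10]but-2-enoate F6. A copper hydride-catalysed asymmetric conjugate reduction (Cu(OAc)2, chiral bisphosphine, polymethylhydrosiloxane, t-BuOH) then comes back to the route at 20.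

**Further compounds**

F1 | step 13 | spiro 1,3-diketone from Dieckmann closure of ring E on ketone 20 | O=C1[C@H]2[C@H](c3ccc(OCc5ccccc5)cc3)c3c(OCc5ccccc5)cc(OCc5ccccc5)cc3[C@H]2[C@H](c3ccc(OCc5ccccc5)cc3)[C@]12C(=O)C[C@H](c1cc(OCc5ccccc5)cc(OCc5ccccc5)c1)[C@H]2c1ccc(OCc5ccccc5)cc1
F2 | step 13 | F1 C-acetylated at the ring-E methylene (acetyl-bearing centre epimerisable) | O=C1[C@H]2[C@H](c3ccc(OCc5ccccc5)cc3)c3c(OCc5ccccc5)cc(OCc5ccccc5)cc3[C@H]2[C@H](c3ccc(OCc5ccccc5)cc3)[C@]12C(=O)C(C(C)=O)[C@H](c1cc(OCc5ccccc5)cc(OCc5ccccc5)c1)[C@H]2c1ccc(OCc5ccccc5)cc1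
F3 | step 8 | 1-(benzyloxy)-4-[(E)-2-nitroethenyl]benzene | [O-][N+](=O)/C=C/c1ccc(OCc2ccccc2)cc1
F4 | step 8 | ketone 10 bearing at C2 a (1R)-1-[4-(benzyloxy)phenyl]-2-nitroethyl group | O=C1[C@H]2[C@H](c3ccc(OCc5ccccc5)cc3)c3c(OCc5ccccc5)cc(OCc5ccccc5)cc3[C@H]2[C@H](c3ccc(OCc5ccccc5)cc3)[C@H]1[C@@H](C[N+](=O)[O-])c1ccc(OCc5ccccc5)cc1
F5 | step 8 | (2R)-2-[4-(benzyloxy)phenyl]-2-[C2 of ketone 10]acetaldehyde | O=C1[C@H]2[C@H](c3ccc(OCc5ccccc5)cc3)c3c(OCc5ccccc5)cc(OCc5ccccc5)cc3[C@H]2[C@H](c3ccc(OCc5ccccc5)cc3)[C@H]1[C@@H](C=O)c1ccc(OCc5ccccc5)cc1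
F6 | step 10 | methyl (2E,4R)-3-[3,5-bis(benzyloxy)phenyl]-4-[4-(benzyloxy)phenyl]-4-[C2 of ketone 10]but-2-enoate | O=C1[C@H]2[C@H](c3ccc(OCc5ccccc5)cc3)c3c(OCc5ccccc5)cc(OCc5ccccc5)cc3[C@H]2[C@H](c3ccc(OCc5ccccc5)cc3)[C@H]1[C@@H](/C(=C\C(=O)OC)c1cc(OCc5ccccc5)cc(OCc5ccccc5)c1)c1ccc(OCc5ccccc5)cc1
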